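A small charge of catalyst, the bench rule says, costs you time and not yield: wait long enough and target equals the substrate used. You have two runs and Friday's flask, charged with 0.2 mol% of free catalyst.

common to all: substrate 0.10 M; free catalyst 0.2 mol%
- Friday's: reagent 2 equiv; the very flask that is asked about, followed so far
- Tuesday's: reagent 3 equiv; run made earlier
- flask: reagent 2.00 equiv; time 4.0 d

| run | time / h | target / % | substrate / % |
|---|---|---|---|
| Friday's | 6.00 | 20 | 46 |
| Friday's | 20.0 | 26 | 0 |
| Friday's | 30.0 | 23 | 2 |
| Friday's | 48.0 | 23 | 0 |
| Friday's | 72.0 | 29 | 2 |
| Friday's | 96.0 | 25 | 0 |
| Tuesday's | 0.667 | 5 | 97 |
| Tuesday's | 2.00 | 8 | 79 |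
| Tuesday's | 4.00 | 21 | 55 |
| Tuesday's | 5.00 | 21 | 43 |
| Tuesday's | 8.00 | 27 | 21 |
| Tuesday's | 10.0 | 29 | 5 |

(each reading ± 2 percentage points)

- north-west: at 4.0 d take out 90% of the target then present, then wait 50 h
- north-east: at 4.0 d add free catalyst, 100% of the amount charged, then wait 50 h
- east: at 4.0 d add reagent, 100% of the amount charged, then wait 50 h
- north: change nothing and wait 50 h more

- in percentages every species weighs as the substrate in it: one side product counts as two
- target that was removed still counts
- steps under discussion: substrate + free catalyst -> catalyst intermediate A; catalyst intermediate A <-> catalyst intermediate B; reagent + catalyst intermediate B <-> catalyst intermediate C; catalyst intermediate C <-> free catalyst + target; substrate + target -> side product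
- additions bring no volume worth counting

* target, in percent of the substrate first charged, at 4.0 d
* which option adds most target ("none" when 2 percentage points or less is all one gets) (north-west / north-east / east / north / none)
* target present, with what was taken out counted in, in percent of the substrate first charged, after north-east
* target present, with what was taken out counted in, in percent of the substrate first charged, after east

Try the rule on Tuesday's run, working from the fraction left. At 0.667 h, substrate reads 97% and target 5%, so the rule holds within the scatter of 2 percentage points. At 2.00 h, 21.0% of the substrate is used, but target reads less than that, 8%. The ratio is 0.381, so the rule has stopped working there.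

The step from substrate and target to side product takes one of each. Its speed goes with the fraction of substrate left times the fraction of target. Tuesday's substrate falls nearly steadily, so I take the catalyst's pace as steady and proportional to its loading. Target stops climbing when this loss matches that pace. Taking the two fractions as roughly alike there, the plateau goes with the square root of the loading, at fixed reagent.

Friday's target readings from 20.0 h on average 25.2%, which gives 5.63. Call this the root ratio, the plateau fraction over the square root of the catalyst fraction.

Substrate is the limiting reagent, reading 0% at 96.0 h in Friday's run, and the step to side product takes substrate, as does the catalyst's first step. So I expect 25.2% at 4.0 d, and no option gaining more than 2 points.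

The forecast said 25% and none, with 25.2% after north-east and 25.2% after east, holding that “the side reaction stopped when the substrate ran out”.

The flask gives 25.2%, and the best option is none. Left ten times as long, target stands at 25.2%. Charged with 0.28 mol% of free catalyst, this flask's target has moved by 5 points. The root ratio gives 29.8% there, against 25.2% at Friday's loading.

    substrate + free catalyst → catalyst intermediate A (k = 39.0 M⁻¹ min⁻¹)
    catalyst intermediate A ⇌ catalyst intermediate B (K = 1.30, k = 4.20 min⁻¹)
    reagent + catalyst intermediate B ⇌ catalyst intermediate C (K = 2.20 M⁻¹, k = 150 M⁻¹ min⁻¹)
    catalyst intermediate C ⇌ free catalyst + target (K = 0.210 M, k = 4.60 min⁻¹)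
    substrate + target → side product (k = 0.0870 M⁻¹ min⁻¹)

For the neighbour charged with 0.8 mol% of free catalyst, the root ratio gives 50.4%. The computed flask gives 49.9%, twice this flask's target, with 0% of its substrate left.

All runs were generated by integration for substances that don't exist, and the scatter is random.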